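Numbering is that of labdane: ring A = C1–C5 + C10, ring B = C5–C10, chain C11–C15 on C9, methyls C17 (on C8), C18/C19 (on C4), C20 (on C10), C16 (on C13).
Cuts: the two acetates; C7=C8 (back to a C7 ketone masked as the C6=C7 silyl enol ether); C11=C12 (Wittig); then C5–C10 and C8–C9 together, which opens rings A and B at once to an acyclic triene; in the triene C5=C6 (Horner–Wadsworth–Emmons), C9–C11 and C10–C20 (carboalumination–acylation), C1–C10 (acetylide) and C3–C4 (allylic Grignard).
Forward: the chain is built from C3–C4 through C1–C10 and C10–C20/C9–C11 to C5=C6, rings A and B then close in one intramolecular Diels–Alder step, the C12–C15 unit is joined at C11, and C7=C8 is made last from the C7 ketone.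
Enabling feature: C5, C10 and C9 are neighbours on ring B, which is a Diels–Alder cyclohexene as soon as C7 carries oxygen, and the four ring A atoms C1–C4 (oxygen on C2) form a tether from C10 to C5.
Stereochemistry: C2 from (R)-epichlorohydrin; C5, C9 and C10 from C2 in the cycloaddition (equatorial silyloxy group on a chair tether, E-enoate, ester-endo mode); C13 from (R)-2-methylsuccinic acid 4-methyl ester.
Key step: step 13

Assumption: 8 (commercial THF solution) attacks the epoxide through its γ-carbon, as allylic Grignard reagents normally do without copper salts; TBS = tert-butyldimethylsilyl, TBDPS = tert-butyldiphenylsilyl.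

Step 1
Reactants: 1 (R)-2-methylsuccinic acid 4-methyl ester
Product: 2 methyl (3R)-4-hydroxy-3-methylbutanoate
Conditions: BH3·SMe2, THF, −10 °C → rt; then MeOH
Reagents that add atoms: none
Why: Borane should reduce the free carboxylic acid (via its acyloxyborane) much faster than the methyl ester, a standard chemoselective borane reduction that turns only C12 into CH2OH and leaves the C13 stereocentre untouched.

Step 2
Reactants: 2 methyl (3R)-4-hydroxy-3-methylbutanoate
Product: 3 methyl (3R)-4-iodo-3-methylbutanoate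
Conditions: I2, PPh3, imidazole, CH2Cl2, 0 °C → rt
Reagents that add atoms: iodine, [I][I]
Why: Appel-type iodination should replace the primary hydroxyl by iodide through SN2 at C12, with no bond change at C13, and it removes the hydroxyl before the hydroxy ester can lactonise.

Step 3
Reactants: 3 methyl (3R)-4-iodo-3-methylbutanoate
Product: 4 (3R)-4-iodo-3-methylbutan-1-ol
Conditions: i-Bu2AlH (2.5 equiv), CH2Cl2, −78 → −20 °C; then aq. potassium sodium tartrate
Reagents that add atoms: none
Why: Hydride reduction of the ester with i-Bu2AlH should give the primary alcohol at low temperature, where the primary iodide is inert and the aluminium alkoxide does not cyclise onto it.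

Step 4
Reactants: 4 (3R)-4-iodo-3-methylbutan-1-ol
Product: 5 tert-butyl{[(3R)-4-iodo-3-methylbutyl]oxy}diphenylsilane
Conditions: TBDPSCl, imidazole, CH2Cl2, 0 °C → rt
Reagents that add atoms: tert-butyl(chloro)diphenylsilane, CC(C)(C)[Si](Cl)(c1ccccc1)c1ccccc1
Why: Silylation of a primary alcohol with a silyl chloride and imidazole is routine and gives an ether that should survive the ylide, acid, hydride and POCl3 steps and fall to fluoride at the end.

Step 5
Reactants: 5 tert-butyl{[(3R)-4-iodo-3-methylbutyl]oxy}diphenylsilane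
Product: 6 {(2R)-4-[(tert-butyldiphenylsilyl)oxy]-2-methylbutyl}triphenylphosphonium iodide
Conditions: PPh3, MeCN, 85 °C
Reagents that add atoms: triphenylphosphine, c1ccc(cc1)P(c1ccccc1)c1ccccc1
Why: SN2 quaternisation of PPh3 by the primary iodide gives the Wittig salt, and the β-methyl branch should only slow the displacement, which heat and concentration offset.

Step 6
Reactants: 7 (R)-epichlorohydrin; 8 prenylmagnesium chloride (3-methylbut-2-en-1-ylmagnesium chloride)
Product: 9 (2R)-1-chloro-4,4-dimethylhex-5-en-2-ol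
Conditions: THF, −40 → 0 °C; then aq. NH4Cl
Reagents that add atoms: none
Why: Epoxide opening by an allylic Grignard reagent is expected at the unsubstituted epoxide carbon with allylic transposition (SE2' delivery of the γ-carbon), which creates the quaternary C4 carrying a vinyl group as masked C5 aldehyde, while no bond to C2 is broken so the configuration of 7 is retained.

Step 7
Reactants: 9 (2R)-1-chloro-4,4-dimethylhex-5-en-2-ol
Product: 11 (5S)-3,3-dimethyloct-1-en-7-yn-5-ol, via terminal epoxide 10 (not isolated)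
Conditions: LiC≡CH·H2NCH2CH2NH2 (3 equiv), DMSO, 0 °C → rt
Reagents that add atoms: lithium acetylide–ethylenediamine complex, [Li+].[C-]#C.NCCN
Why: Excess acetylide should first close the chlorohydrin to epoxide 10 (intramolecular Williamson reaction) and then open it at the CH2 terminus (SN2 alkynylation of a terminal epoxide), forming C1–C10 without touching the C2–O bond.

Step 8
Reactants: 11 (5S)-3,3-dimethyloct-1-en-7-yn-5-ol
Product: 12 tert-butyl{[(5S)-3,3-dimethyloct-1-en-7-yn-5-yl]oxy}diphenylsilane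
Conditions: TBDPSCl, imidazole, DMF, rt
Reagents that add atoms: tert-butyl(chloro)diphenylsilane, CC(C)(C)[Si](Cl)(c1ccccc1)c1ccccc1
Why: Standard silylation of the secondary alcohol installs a bulky ether that should tolerate Me3Al, acid and base and later acts as the equatorial control group of the cycloaddition.

Step 9
Reactants: 12 tert-butyl{[(5S)-3,3-dimethyloct-1-en-7-yn-5-yl]oxy}diphenylsilane
Product: 14 methyl (2E,5S)-5-[(tert-butyldiphenylsilyl)oxy]-3,7,7-trimethylnona-2,8-dienoate, via E-alkenylalane 13 (not isolated)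
Conditions: Me3Al, Cp2ZrCl2 (cat.), CH2Cl2, 0 °C → rt; then ClCO2Me, 0 °C → rt
Reagents that add atoms: trimethylaluminium, C[Al](C)C; methyl chloroformate, COC(=O)Cl
Why: Zirconium-catalysed carboalumination (Negishi) should add methyl and aluminium syn across the terminal alkyne with methyl on C10 and aluminium on C9, and acylation of the alkenylalane by the chloroformate with retention fixes the E-enoate in which C20 is cis to the ester, the hindered monosubstituted alkene and the silyl ether being expected to stay inert.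

Step 10
Reactants: 14 methyl (2E,5S)-5-[(tert-butyldiphenylsilyl)oxy]-3,7,7-trimethylnona-2,8-dienoate
Product: 16 methyl (2E,5S)-5-[(tert-butyldiphenylsilyl)oxy]-3,7,7-trimethyl-8-oxooct-2-enoate, via vicinal diol 15 (not isolated)
Conditions: OsO4 (cat.), NaIO4, 2,6-lutidine, dioxane–H2O, rt
Reagents that add atoms: osmium tetroxide, O=[Os](=O)(=O)=O; sodium periodate, [Na+].[O-]I(=O)(=O)=O
Why: In this Lemieux–Johnson cleavage OsO4 should dihydroxylate the isolated monosubstituted alkene in preference to the electron-poor trisubstituted enoate, and periodate cleaves the diol to the non-enolisable C5 aldehyde.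

Step 11
Reactants: 16 methyl (2E,5S)-5-[(tert-butyldiphenylsilyl)oxy]-3,7,7-trimethyl-8-oxooct-2-enoate; 17 diethyl (2-oxobutyl)phosphonate
Product: 19 methyl (2E,5S,8E)-5-[(tert-butyldiphenylsilyl)oxy]-3,7,7-trimethyl-10-oxododeca-2,8-dienoate, via sodium phosphonate 18 (not isolated)
Conditions: NaH, THF, 0 °C; then 16, 0 °C → rt
Reagents that add atoms: none
Why: Horner–Wadsworth–Emmons olefination of the non-enolisable aldehyde with the stabilised β-ketophosphonate anion should give the E-enone C5=C6 (reversible addition, elimination through the less crowded oxaphosphetane).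

Step 12
Reactants: 19 methyl (2E,5S,8E)-5-[(tert-butyldiphenylsilyl)oxy]-3,7,7-trimethyl-10-oxododeca-2,8-dienoate
Product: 20 methyl (2E,5S,8E,10Z)-10-[(tert-butyldimethylsilyl)oxy]-5-[(tert-butyldiphenylsilyl)oxy]-3,7,7-trimethyldodeca-2,8,10-trienoate
Conditions: TBSOTf, Et3N, CH2Cl2, −78 → 0 °C
Reagents that add atoms: tert-butyldimethylsilyl trifluoromethanesulfonate, CC(C)(C)[Si](C)(C)OS(=O)(=O)C(F)(F)F
Why: Soft enolisation (silyl triflate, tertiary amine) can only occur toward C8 because C4 is quaternary, and it should give the Z-enol ether with C17 cis to oxygen, a 2-silyloxydiene whose terminal methyl points outward so that the s-cis conformer is accessible.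

Step 13
Reactants: 20 methyl (2E,5S,8E,10Z)-10-[(tert-butyldimethylsilyl)oxy]-5-[(tert-butyldiphenylsilyl)oxy]-3,7,7-trimethyldodeca-2,8,10-trienoate
Product: 21 methyl (1R,2S,4aR,7R,8aR)-3-[(tert-butyldimethylsilyl)oxy]-7-[(tert-butyldiphenylsilyl)oxy]-2,5,5,8a-tetramethyl-1,2,4a,5,6,7,8,8a-octahydronaphthalene-1-carboxylate
Conditions: toluene (0.01 M), BHT (cat.), 185 °C, sealed tube (base-washed glass)
Reagents that add atoms: none
Why: Concerted, suprafacial [4π+2π] cycloaddition in which the 2-silyloxydiene C5=C6–C7=C8 adds across the E-enoate C9=C10 to form C5–C10 and C8–C9; the closest known reaction type is the thermal intramolecular Diels–Alder reaction of 1,7,9-decatrienoates to trans-decalins, including cases whose dienophile carries the methyl that becomes angular. Ring B closes as the new cyclohexene itself (six-membered, enol ether at C6=C7), and ring A closes in the fused mode as the six-membered carbocycle made of the tether C1–C4 and the new C5–C10 bond. The cis relation of C20 and C11 follows from the E geometry of the enoate, the trans relation of H5 and C20 from the ester-endo transition state with a chair-like tether, and C8 (C17 cis to C11, erased later) from the Z-enol ether with its outward methyl. The absolute sense at C5, C9 and C10 is dictated by C2, whose silyloxy group should stay equatorial on the chair tether because an axial position would be 1,3-diaxial to both C20 and the axial C4 methyl. The step needs endo (trans-fusion) and π-facial selectivity: the first is expected from the endo preference of the E-ester and the strain-free chair tether (the cis-fused alternative folds the tether beside the C10 methyl), the second from the C2 silyl ether, while the C4 gem-dimethyl group favours the reactive rotamer and the silyloxy group raises the diene HOMO, although the tether imposes the electronically less favoured orientation, hence the high temperature.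

Step 14
Reactants: 21 (the cycloadduct ester)
Product: 22 [(1R,2S,4aR,7R,8aR)-3-[(tert-butyldimethylsilyl)oxy]-7-[(tert-butyldiphenylsilyl)oxy]-2,5,5,8a-tetramethyl-1,2,4a,5,6,7,8,8a-octahydronaphthalen-1-yl]methanol
Conditions: i-Bu2AlH (3 equiv), CH2Cl2, −78 → −20 °C; then aq. potassium sodium tartrate
Reagents that add atoms: none
Why: Hydride reduction of the hindered ester with i-Bu2AlH should give the C11 alcohol while the silyl enol ether, which masks the C7 ketone, and the silyl ether are inert to the reagent.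

Step 15
Reactants: 22 (the C11 alcohol)
Product: 23 (1R,2S,4aR,7R,8aR)-3-[(tert-butyldimethylsilyl)oxy]-7-[(tert-butyldiphenylsilyl)oxy]-2,5,5,8a-tetramethyl-1,2,4a,5,6,7,8,8a-octahydronaphthalene-1-carbaldehyde
Conditions: Dess–Martin periodinane, NaHCO3, CH2Cl2, 0 °C → rt
Reagents that add atoms: none
Why: Dess–Martin oxidation under bicarbonate buffer should convert the hindered primary alcohol into the aldehyde without free acid that would hydrolyse the enol ether and without base that could epimerise C9.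

Step 16
Reactants: 23 (the C11 aldehyde); 6 {(2R)-4-[(tert-butyldiphenylsilyl)oxy]-2-methylbutyl}triphenylphosphonium iodide
Product: 25 (11Z)-2,15-bis[(tert-butyldiphenylsilyl)oxy]-7-[(tert-butyldimethylsilyl)oxy]labda-6,11-diene (C2, C5, C9, C10, C13 arranged as in 33; C17 cis to C20), via phosphorus ylide 24 (not isolated)
Conditions: 6, NaN(SiMe3)2, THF, 0 °C; then 23, −78 °C → rt
Reagents that add atoms: none
Why: In this Wittig olefination the non-stabilised ylide should add to the aldehyde faster than it deprotonates C9 and give the Z-alkene C11=C12 by kinetic oxaphosphetane formation, the alkene geometry being irrelevant after step 18 and C13 arriving preformed from 6.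

Step 17
Reactants: 25 (the Z-alkene enol silyl ether)
Product: 27 (11Z)-2,15-bis[(tert-butyldiphenylsilyl)oxy]labd-11-en-7-one with equatorial C17 (H8 trans to H9), via 8-epi ketone 26 (not isolated)
Conditions: 1 M HCl (aq), THF, 0 °C → rt; then K2CO3, MeOH, rt
Reagents that add atoms: none
Why: Dilute acid should hydrolyse the enol silyl ether by protonation at C6 while the diphenylsilyl ethers survive, and carbonate then equilibrates C8 through the enolate so that C17 leaves the axial site, where it is 1,3-diaxial to C20, for the equatorial one (thermodynamic epimerisation).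

Step 18
Reactants: 27 (the Z-alkene ketone)
Product: 28 2,15-bis[(tert-butyldiphenylsilyl)oxy]labdan-7-one (C17 equatorial; other centres as in 33)
Conditions: H2 (1 atm), Pd/C, EtOAc, rt
Reagents that add atoms: none
Why: Catalytic hydrogenation over Pd/C should saturate the unhindered disubstituted alkene, the ketone and silyl ethers being inert and the ring alkene not yet present, so no selectivity between alkenes is asked for.

Step 19
Reactants: 28 (the saturated ketone)
Product: 29 2,15-bis[(tert-butyldiphenylsilyl)oxy]labdan-7-ol with axial 7-OH (cis to H5 and H9, trans to H8)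
Conditions: LiBH(s-Bu)3, THF, −78 °C; then H2O
Reagents that add atoms: none
Why: The bulky trialkylborohydride should attack the cyclohexanone from the equatorial direction (steric approach control), giving the axial C7 alcohol that is anti-periplanar to the axial H8.

Step 20
Reactants: 29 (the axial C7 alcohol)
Product: 31 (2R,5R,9R,10R,13S)-2,15-bis[(tert-butyldiphenylsilyl)oxy]labd-7-ene, via C7 dichlorophosphate 30 (not isolated)
Conditions: POCl3, pyridine, 0 → 60 °C
Reagents that add atoms: none
Why: Pyridine-induced E2 elimination of the dichlorophosphate requires a trans-diaxial hydrogen, and of the two available (H8 and axial H6) loss of the tertiary H8 should prevail to give the more substituted C7=C8 alkene (Zaitsev orientation, as with cis-2-methylcyclohexanol derivatives).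

Step 21
Reactants: 31 (the bis-silyl ether)
Product: 32 (2R,5R,9R,10R,13S)-labd-7-ene-2,15-diol
Conditions: Bu4NF, THF, rt → 50 °C
Reagents that add atoms: none
Why: Fluoride-induced desilylation (formation of Si–F bonds) should cleave both silyl ethers without affecting the trisubstituted alkene or any stereocentre.

Step 22
Reactants: 32 (the diol)
Product: 33 (2R,5R,9R,10R,13S)-labd-7-ene-2,15-diyl diacetate (target)
Conditions: Ac2O, pyridine, DMAP (cat.), CH2Cl2, rt
Reagents that add atoms: acetic anhydride, CC(=O)OC(C)=O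
Why: DMAP-catalysed acylation with acetic anhydride should esterify the primary C15 and the equatorial secondary C2 alcohol to give the target diacetate.

Compound list
1 | (R)-2-methylsuccinic acid 4-methyl ester [(2R)-4-methoxy-2-methyl-4-oxobutanoic acid] | COC(=O)C[C@@H](C)C(=O)O | starting material
2 | methyl (3R)-4-hydroxy-3-methylbutanoate | COC(=O)C[C@@H](C)CO | intermediate
3 | methyl (3R)-4-iodo-3-methylbutanoate | COC(=O)C[C@@H](C)CI | intermediate
4 | (3R)-4-iodo-3-methylbutan-1-ol | OCC[C@@H](C)CI | intermediate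
5 | tert-butyl{[(3R)-4-iodo-3-methylbutyl]oxy}diphenylsilane | CC(C)(C)[Si](c1ccccc1)(c1ccccc1)OCC[C@@H](C)CI | intermediate
6 | {(2R)-4-[(tert-butyldiphenylsilyl)oxy]-2-methylbutyl}triphenylphosphonium iodide | CC(C)(C)[Si](c1ccccc1)(c1ccccc1)OCC[C@@H](C)C[P+](c1ccccc1)(c1ccccc1)c1ccccc1.[I-] | intermediate
7 | (R)-epichlorohydrin [(2R)-2-(chloromethyl)oxirane] | ClC[C@H]1CO1 | starting material
8 | prenylmagnesium chloride (3-methylbut-2-en-1-ylmagnesium chloride) | CC(C)=CC[Mg]Cl | starting material
9 | (2R)-1-chloro-4,4-dimethylhex-5-en-2-ol | ClC[C@H](O)CC(C)(C)C=C | intermediate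
10 | (2R)-2-(2,2-dimethylbut-3-en-1-yl)oxirane (formed in the flask) | C=CC(C)(C)C[C@@H]1CO1 | intermediate
11 | (5S)-3,3-dimethyloct-1-en-7-yn-5-ol | C#CC[C@H](O)CC(C)(C)C=C | intermediate
12 | tert-butyl{[(5S)-3,3-dimethyloct-1-en-7-yn-5-yl]oxy}diphenylsilane | C#CC[C@H](O[Si](c1ccccc1)(c1ccccc1)C(C)(C)C)CC(C)(C)C=C | intermediate
13 | (1E)-alkenyldimethylalane from syn addition of Me–Al to 12: dimethyl{(1E)-4-[(tert-butyldiphenylsilyl)oxy]-2,6,6-trimethylocta-1,7-dien-1-yl}alane, carbinol centre as in 12 (formed in the flask) | C[Al](C)/C=C(\C)C[C@H](O[Si](c1ccccc1)(c1ccccc1)C(C)(C)C)CC(C)(C)C=C | intermediate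
14 | methyl (2E,5S)-5-[(tert-butyldiphenylsilyl)oxy]-3,7,7-trimethylnona-2,8-dienoate | COC(=O)/C=C(\C)C[C@H](O[Si](c1ccccc1)(c1ccccc1)C(C)(C)C)CC(C)(C)C=C | intermediate
15 | methyl (2E,5S)-5-[(tert-butyldiphenylsilyl)oxy]-8,9-dihydroxy-3,7,7-trimethylnon-2-enoate, both C8 epimers (formed in the flask) | COC(=O)/C=C(\C)C[C@H](O[Si](c1ccccc1)(c1ccccc1)C(C)(C)C)CC(C)(C)C(O)CO | intermediate
16 | methyl (2E,5S)-5-[(tert-butyldiphenylsilyl)oxy]-3,7,7-trimethyl-8-oxooct-2-enoate | COC(=O)/C=C(\C)C[C@H](O[Si](c1ccccc1)(c1ccccc1)C(C)(C)C)CC(C)(C)C=O | intermediate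
17 | diethyl (2-oxobutyl)phosphonate | CCC(=O)CP(=O)(OCC)OCC | starting material
18 | sodium salt of the carbanion of 17 (formed in the flask) | CCC(=O)[CH-]P(=O)(OCC)OCC.[Na+] | intermediate
19 | methyl (2E,5S,8E)-5-[(tert-butyldiphenylsilyl)oxy]-3,7,7-trimethyl-10-oxododeca-2,8-dienoate | COC(=O)/C=C(\C)C[C@H](O[Si](c1ccccc1)(c1ccccc1)C(C)(C)C)CC(C)(C)/C=C/C(=O)CC | intermediate
20 | methyl (2E,5S,8E,10Z)-10-[(tert-butyldimethylsilyl)oxy]-5-[(tert-butyldiphenylsilyl)oxy]-3,7,7-trimethyldodeca-2,8,10-trienoate | COC(=O)/C=C(\C)C[C@H](O[Si](c1ccccc1)(c1ccccc1)C(C)(C)C)CC(C)(C)/C=C/C(O[Si](C)(C)C(C)(C)C)=C/C | intermediate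
21 | methyl (1R,2S,4aR,7R,8aR)-3-[(tert-butyldimethylsilyl)oxy]-7-[(tert-butyldiphenylsilyl)oxy]-2,5,5,8a-tetramethyl-1,2,4a,5,6,7,8,8a-octahydronaphthalene-1-carboxylate (trans-fused; C11, C17 and C20 on one face; 2-silyloxy equatorial) | COC(=O)[C@@H]1[C@H](C)C(O[Si](C)(C)C(C)(C)C)=C[C@@H]2C(C)(C)C[C@@H](O[Si](c3ccccc3)(c3ccccc3)C(C)(C)C)C[C@@]12C | intermediate
22 | [(1R,2S,4aR,7R,8aR)-3-[(tert-butyldimethylsilyl)oxy]-7-[(tert-butyldiphenylsilyl)oxy]-2,5,5,8a-tetramethyl-1,2,4a,5,6,7,8,8a-octahydronaphthalen-1-yl]methanol | OC[C@@H]1[C@H](C)C(O[Si](C)(C)C(C)(C)C)=C[C@@H]2C(C)(C)C[C@@H](O[Si](c3ccccc3)(c3ccccc3)C(C)(C)C)C[C@@]12C | intermediate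
23 | (1R,2S,4aR,7R,8aR)-3-[(tert-butyldimethylsilyl)oxy]-7-[(tert-butyldiphenylsilyl)oxy]-2,5,5,8a-tetramethyl-1,2,4a,5,6,7,8,8a-octahydronaphthalene-1-carbaldehyde | O=C[C@@H]1[C@H](C)C(O[Si](C)(C)C(C)(C)C)=C[C@@H]2C(C)(C)C[C@@H](O[Si](c3ccccc3)(c3ccccc3)C(C)(C)C)C[C@@]12C | intermediate
24 | {(2R)-4-[(tert-butyldiphenylsilyl)oxy]-2-methylbutylidene}triphenylphosphorane (formed in the flask) | CC(C)(C)[Si](c1ccccc1)(c1ccccc1)OCC[C@@H](C)C=P(c1ccccc1)(c1ccccc1)c1ccccc1 | intermediate
25 | (11Z)-2,15-bis[(tert-butyldiphenylsilyl)oxy]-7-[(tert-butyldimethylsilyl)oxy]labda-6,11-diene; C2, C5, C9, C10, C13 arranged as in 33, C17 cis to C20 | CC(C)(C)[Si](c1ccccc1)(c1ccccc1)OCC[C@@H](C)/C=C\[C@@H]1[C@H](C)C(O[Si](C)(C)C(C)(C)C)=C[C@@H]2C(C)(C)C[C@@H](O[Si](c3ccccc3)(c3ccccc3)C(C)(C)C)C[C@@]12C | intermediate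
26 | (11Z)-2,15-bis[(tert-butyldiphenylsilyl)oxy]labd-11-en-7-one, 8-epimer with axial C17 cis to C20 (formed in the flask) | CC(C)(C)[Si](c1ccccc1)(c1ccccc1)OCC[C@@H](C)/C=C\[C@@H]1[C@H](C)C(=O)C[C@@H]2C(C)(C)C[C@@H](O[Si](c3ccccc3)(c3ccccc3)C(C)(C)C)C[C@@]12C | intermediate
27 | (11Z)-2,15-bis[(tert-butyldiphenylsilyl)oxy]labd-11-en-7-one, C17 equatorial (H8 trans to H9) | CC(C)(C)[Si](c1ccccc1)(c1ccccc1)OCC[C@@H](C)/C=C\[C@@H]1[C@@H](C)C(=O)C[C@@H]2C(C)(C)C[C@@H](O[Si](c3ccccc3)(c3ccccc3)C(C)(C)C)C[C@@]12C | intermediate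
28 | 2,15-bis[(tert-butyldiphenylsilyl)oxy]labdan-7-one, C17 equatorial, other centres as in 33 | CC(C)(C)[Si](c1ccccc1)(c1ccccc1)OCC[C@@H](C)CC[C@@H]1[C@@H](C)C(=O)C[C@@H]2C(C)(C)C[C@@H](O[Si](c3ccccc3)(c3ccccc3)C(C)(C)C)C[C@@]12C | intermediate
29 | 2,15-bis[(tert-butyldiphenylsilyl)oxy]labdan-7-ol, 7-OH axial (cis to H5 and H9, trans to H8) | CC(C)(C)[Si](c1ccccc1)(c1ccccc1)OCC[C@@H](C)CC[C@@H]1[C@@H](C)[C@@H](O)C[C@@H]2C(C)(C)C[C@@H](O[Si](c3ccccc3)(c3ccccc3)C(C)(C)C)C[C@@]12C | intermediate
30 | C7 dichlorophosphate of 29 (formed in the flask) | CC(C)(C)[Si](c1ccccc1)(c1ccccc1)OCC[C@@H](C)CC[C@@H]1[C@@H](C)[C@@H](OP(=O)(Cl)Cl)C[C@@H]2C(C)(C)C[C@@H](O[Si](c3ccccc3)(c3ccccc3)C(C)(C)C)C[C@@]12C | intermediate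
31 | (2R,5R,9R,10R,13S)-2,15-bis[(tert-butyldiphenylsilyl)oxy]labd-7-ene | CC(C)(C)[Si](c1ccccc1)(c1ccccc1)OCC[C@@H](C)CC[C@@H]1C(C)=CC[C@@H]2C(C)(C)C[C@@H](O[Si](c3ccccc3)(c3ccccc3)C(C)(C)C)C[C@@]12C | intermediate
32 | (2R,5R,9R,10R,13S)-labd-7-ene-2,15-diol | OCC[C@@H](C)CC[C@@H]1C(C)=CC[C@@H]2C(C)(C)C[C@@H](O)C[C@@]12C | intermediate
33 | (2R,5R,9R,10R,13S)-labd-7-ene-2,15-diyl diacetate (CNP0220683.1) | CC(=O)OCC[C@@H](C)CC[C@@H]1C(C)=CC[C@@H]2C(C)(C)C[C@@H](OC(C)=O)C[C@@]12C | target

Total step count: 22 (5 steps to the side-chain salt 6, 17 on the main line).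
Longest linear sequence: 17 steps (steps 6–22, from 7 to 33).

Steps most likely to fail

Step 13. The β,β-disubstituted enoate is a sluggish dienophile and the tether enforces the electronically less favoured orientation. At the temperature required, loss of the enol silyl group or leakage through the exo (cis-fused) transition state may therefore compete. The fallback raises the dienophile to the aldehyde oxidation level before cyclisation. Setting out from 20, i-Bu2AlH (CH2Cl2, −78 °C) should reduce the enoate to the (2E)-allylic alcohol triene F1, and MnO2 should oxidise it to the (2E)-enal triene F2. The enal has a lower LUMO and can be activated by Me2AlCl at −78 °C, where thermal E/Z isomerisation is not an issue. Its cycloaddition through the same endo chair transition state would give aldehyde 23 directly, where the route is rejoined; steps 14 and 15 are then not needed.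

Step 16. Addition of the β-branched ylide to the hindered aldehyde may be slow enough for deprotonation at C9 to intervene, leading to epimerisation or recovered aldehyde. The fallback is a Julia–Kocienski olefination. Setting out from iodide 5, 1-phenyl-1H-tetrazole-5-thiol with K2CO3 in DMF should give the tetrazolyl thioether F3, and H2O2 with (NH4)6Mo7O24 the tetrazolyl sulfone F4. KN(SiMe3)2 in DME at −60 °C generates the potassium sulfonyl carbanion F5, which adds to 23 and, after Smiles rearrangement and loss of SO2, should give the (11E)-alkene enol silyl ether F6. Treatment as in step 17 leads through the (11E) 8-epi ketone F7 to the (11E) ketone F8, and hydrogenation as in step 18 returns to 28.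

Step 20. Anti-elimination toward C6 or substitution by chloride may compete with loss of H8, giving the C6=C7 isomer. The fallback fixes the alkene position at the enolate stage. Setting out from ketone 28, BrMgN(i-Pr)2 in ether (equilibrating conditions) should give the more substituted bromomagnesium enolate F9, which PhNTf2 traps as the C7 enol triflate F10 with the C7=C8 double bond in place. Reduction with Pd(OAc)2, PPh3, HCO2H and Bu3N in DMF should then replace the triflate by hydrogen and give 31, where the route is rejoined; steps 19 and 20 are bypassed.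

Further compounds
F1 | step 13 | (2E,5S,8E,10Z)-10-[(tert-butyldimethylsilyl)oxy]-5-[(tert-butyldiphenylsilyl)oxy]-3,7,7-trimethyldodeca-2,8,10-trien-1-ol | OC/C=C(\C)C[C@H](O[Si](c1ccccc1)(c1ccccc1)C(C)(C)C)CC(C)(C)/C=C/C(O[Si](C)(C)C(C)(C)C)=C/C
F2 | step 13 | (2E,5S,8E,10Z)-10-[(tert-butyldimethylsilyl)oxy]-5-[(tert-butyldiphenylsilyl)oxy]-3,7,7-trimethyldodeca-2,8,10-trienal | O=C/C=C(\C)C[C@H](O[Si](c1ccccc1)(c1ccccc1)C(C)(C)C)CC(C)(C)/C=C/C(O[Si](C)(C)C(C)(C)C)=C/C
F3 | step 16 | 5-({(2R)-4-[(tert-butyldiphenylsilyl)oxy]-2-methylbutyl}sulfanyl)-1-phenyl-1H-tetrazole | CC(C)(C)[Si](c1ccccc1)(c1ccccc1)OCC[C@@H](C)CSc1nnnn1-c2ccccc2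
F4 | step 16 | 5-({(2R)-4-[(tert-butyldiphenylsilyl)oxy]-2-methylbutyl}sulfonyl)-1-phenyl-1H-tetrazole | CC(C)(C)[Si](c1ccccc1)(c1ccccc1)OCC[C@@H](C)CS(=O)(=O)c1nnnn1-c2ccccc2
F5 | step 16 | potassium salt of the α-sulfonyl carbanion of F4 | CC(C)(C)[Si](c1ccccc1)(c1ccccc1)OCC[C@@H](C)[CH-]S(=O)(=O)c1nnnn1-c2ccccc2.[K+]
F6 | step 16 | (11E)-2,15-bis[(tert-butyldiphenylsilyl)oxy]-7-[(tert-butyldimethylsilyl)oxy]labda-6,11-diene (11E isomer of 25) | CC(C)(C)[Si](c1ccccc1)(c1ccccc1)OCC[C@@H](C)/C=C/[C@@H]1[C@H](C)C(O[Si](C)(C)C(C)(C)C)=C[C@@H]2C(C)(C)C[C@@H](O[Si](c3ccccc3)(c3ccccc3)C(C)(C)C)C[C@@]12C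
F7 | step 16 | (11E)-2,15-bis[(tert-butyldiphenylsilyl)oxy]labd-11-en-7-one, 8-epimer with axial C17 | CC(C)(C)[Si](c1ccccc1)(c1ccccc1)OCC[C@@H](C)/C=C/[C@@H]1[C@H](C)C(=O)C[C@@H]2C(C)(C)C[C@@H](O[Si](c3ccccc3)(c3ccccc3)C(C)(C)C)C[C@@]12C
F8 | step 16 | (11E)-2,15-bis[(tert-butyldiphenylsilyl)oxy]labd-11-en-7-one, C17 equatorial | CC(C)(C)[Si](c1ccccc1)(c1ccccc1)OCC[C@@H](C)/C=C/[C@@H]1[C@@H](C)C(=O)C[C@@H]2C(C)(C)C[C@@H](O[Si](c3ccccc3)(c3ccccc3)C(C)(C)C)C[C@@]12C
F9 | step 20 | bromomagnesium C7=C8 enolate of 28 | CC(C)(C)[Si](c1ccccc1)(c1ccccc1)OCC[C@@H](C)CC[C@@H]1C(C)=C(O[Mg]Br)C[C@@H]2C(C)(C)C[C@@H](O[Si](c3ccccc3)(c3ccccc3)C(C)(C)C)C[C@@]12C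
F10 | step 20 | 2,15-bis[(tert-butyldiphenylsilyl)oxy]labd-7-en-7-yl trifluoromethanesulfonate | CC(C)(C)[Si](c1ccccc1)(c1ccccc1)OCC[C@@H](C)CC[C@@H]1C(C)=C(OS(=O)(=O)C(F)(F)F)C[C@@H]2C(C)(C)C[C@@H](O[Si](c3ccccc3)(c3ccccc3)C(C)(C)C)C[C@@]12C
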